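## Structural features

Guanipiperazine A is a guanine (2-amino-1,7-dihydropurin-6-one) bonded through C8 to a benzene ring, ring A. Ring A carries four groups: a free phenol OH, the guanine C8 on one side of it, a diaryl ether oxygen on the other side, and a CH2 group para to the OH. The ether oxygen leads to a para-phenylene, ring B, whose far end carries a second CH2. The two CH2 groups end on C5 (ring A side) and C2 (ring B side) of a piperazine. Three atoms of ring A, the oxygen, four atoms of ring B, the two CH2 groups and four piperazine atoms form a 14-membered meta,para-cyclophane bridged across the piperazine. The only stereocentres are piperazine C2 and C5. They stand 1,4 to each other, are both S and cis, and each is the α-carbon of an arylalanine unit, so the piperazine is a reduced L,L-diketopiperazine. The fragile parts are the electron-rich phenol of ring A (oxidation), the two basic secondary amines, and the amphoteric, poorly soluble guanine. The real difficulty is closing the short, strained cyclophane without touching the α-centres, followed by placing four different groups correctly on ring A. The key step uses the benzylic CH2 between ring A and piperazine C5: when the piperazine is traced back to an open dipeptide, this carbon is the β-methyl of an N-terminal alanine, within reach of a palladium held by the neighbouring amide nitrogen and the C-terminal carboxylate.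

## Logic of the disconnections

20 to 19: the two N–CO2tBu bonds are cut. The polar, basic diamine is released only in the last step, so every earlier compound is neutral and can be chromatographed. The forward step needs only that guanine, phenol and diaryl ether tolerate acid.

19 to 15 and 16: the C8–N7 and C8–N9 bonds of the imidazole ring are cut. This removes the least tractable part of the molecule and takes it from a commercial pyrimidine; ring A is left with an aldehyde carbon. The forward step needs the aldehyde ortho to the phenol, both piperazine nitrogens masked, and an oxidation mild enough for the phenol.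

15 to 14, 13 and 12: the ring A C–CHO bond is cut, then the benzyl–oxygen bond and the two carbamates. The free phenol directs formylation to its only open ortho position, so the tetrasubstituted ring A reduces to a trisubstituted one with no regiochemical choice. The demand is the order of events: the carbamates go on before the phenol is freed, so that neither amine can meet formaldehyde or the aldehyde.

12 to 11, 9 (through 10) and 8: the C3 and C6 methylenes are taken back to carbonyl groups, and the N4–C3 lactam bond is then cut. This reveals an L,L-dipeptide inside a monocyclic 14-membered ring, the most flexible form the cyclophane can take. The forward steps need the amine and an ester to meet across the ring through a cis amide, and a reduction that leaves the aryl ethers alone.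

8 to 7: the ring A C(aryl)–CH2 bond is cut. The macrocycle becomes a linear dipeptide whose N-terminal residue is plain alanine, ring A becomes an aryl iodide, and both stereocentres are now purchased ones. The forward step must pick one methyl C–H bond out of many, close a strained 14-membered ring instead of coupling two molecules, and spare both α-centres. For that it needs a free carboxylic acid, an amide N–H next to it, and an alanine nitrogen with no N–H.

7 to 6, 5, and then 3 and 4: the ester C–O bond, the C–I bond and the ring A C–O bond of the diaryl ether are cut. The ether comes from a phenol and a boronic acid under neutral conditions, and iodine is placed by the stronger para-directing power of the alkoxy group. The demands are para selectivity to the benzyloxy group and an ester that falls to acid, because hydroxide would open the phthalimide.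

3 to 1 and 2: the N1–C6 amide bond is cut to two commercial amino acid derivatives. The coupling must acylate nitrogen in the presence of the free phenol and must not epimerise the activated alanine.

## Other disconnections considered

Alternative 1: The cut is through C8–N7 and C8–N9 of the guanine. In the forward direction the di-Boc macrocyclic salicylaldehyde A2 condenses with the 5-amino group of 16, the 6-amino group closes onto the imine carbon, and oxidation aromatises the imidazole to give N,N'-di-Boc guanipiperazine A, A1.
- In its favour: the purine arrives last from a commercial heterocycle, no cross-coupling on an unprotected purine is needed, and the bonds formed are carbon–nitrogen bonds made by condensation, the most dependable kind in the whole problem.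
- Against it as the defining disconnection: it forms neither the cyclophane nor a stereocentre; all the hard structure is already in A2, and the question of how to make A2 stays open.
- Comparison: on structure it addresses the easy half of the molecule, whereas the chosen plan addresses the ring. On mechanism it is the safer reaction, and on that point it is the better of the two. On step economy there is no difference, because A2 is compound 15 and A1 is compound 19, and the chosen route ends with exactly this move (step 12). The two plans are complementary, not rivals.

Alternative 2: The cut is through both C–N bonds at the stereocentres. The achiral diaryl ether bis-(E)-allylic trichloroacetimidate A3 would be rearranged on both arms by di-μ-chlorobis[(η5-(S)-(pR)-2-(2'-(4'-isopropyl)oxazolinyl)cyclopentadienyl-1-C,3'-N)(η4-tetraphenylcyclobutadiene)cobalt]dipalladium (COP-Cl) to the (S,S)-bis(allylic trichloroacetamide) A4.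
- In its favour: both centres are set in one operation by the catalyst, either enantiomer is available, and a two-fold reaction diverts most of the minor enantiomer into a separable diastereomer. The diaryl ether and the ring A pattern are built while no stereocentre exists, so nothing can epimerise there; on this point it is better than the chosen plan, which carries two α-centres through steps 2 to 5.
- Mechanism: the rearrangement stays at divalent palladium, runs near room temperature and is a well-behaved aza-Claisen-type process, gentler than the 90 °C divalent/tetravalent cycle of step 5. On mildness of the single event it is at least the equal.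
- Against it here: it makes the stereocentres but not the rings. After A4 the amides must be cleaved, each vinyl group cut down to an aldehyde carbon α to nitrogen (a configurationally labile arrangement), and each nitrogen joined to the carbon of the other arm. The piperazine and the 14-membered ring would then close in one double condensation in competition with intermolecular condensation. The hard step is postponed and rests on epimerisable material.
- Further cost: A3 needs two (E)-4-arylbut-2-enyl arms, whose double bonds can drift into conjugation with the arenes. The two stereocentres of the target are α-carbons of natural configuration that can be bought, so catalytic asymmetric generation gains little. The route would be clearly longer.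

Alternative 3: The cut is the C5–CH2 bond, with C5 as a glycine carbon of a diketopiperazine. In the forward direction CsF would desilylate the ring A silyl ether of A5 (tert-butyldimethylsilyl assumed). The phenoxide would expel the para benzylic chloride to give the para-quinone methide A6, and the glycine enolate of the N-Boc-activated diketopiperazine would add to the exocyclic carbon to give the macrocyclic diketopiperazine A7.
- In its favour: one metal-free step forms the carbon–carbon bond, the C5 stereocentre and the ring. Only one chiral amino acid is needed. The cis relationship is enforced by geometry, since only the enolate face on the side of the tyrosine arm can reach. The ring A phenol emerges free, which saves a debenzylation; on that point it is better than the chosen plan.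
- Against it here: fluoride and a phenoxide are weak bases for a lactam α-proton, so enolate and quinone methide may not coexist in useful amounts. A6 can be trapped by fluoride or by a second molecule, and the N-Boc imide is itself open to nucleophiles. The tyrosine α-proton may exchange under the same conditions, which would erode enantiopurity because the bridge would then form on the other face.
- Structure: the ring is closed onto a rigid diketopiperazine that must bend into a boat, whereas step 5 closes it on an open dipeptide.
- Mechanism and step economy: both plans make the same bond, one by ionic 1,6-addition, the other by C–H metalation. The step count would be similar, since A5 needs a separately built ring A with silyl ether and chloromethyl group, and the N-benzyl group must be removed later. The chosen plan is preferred because its stereocentres are never enolisable under the key conditions and the site of bond formation is fixed by chelation, not by a balance of acidities.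

Key step: step 5

Remarks on the chemistry before the steps:
- No structural correction is needed. Compounds 7 and 8 are L,L and map onto the (2S,5S)-piperazine; the descriptors stay S because CH2N takes the place of the carbonyl carbon in the priority order.
- The acid of 7 is carried as a tert-butyl ester, not a methyl ester. Hydroxide strong enough to saponify a methyl ester would also open the phthalimide to a phthalamic acid.
- The peptide bond is made first, so no carbamate is needed on the tyrosine nitrogen and one protection/deprotection pair disappears.
- Acid 8 is converted to its methyl ester before the phthalimide is removed, because a free amine does not close onto a carboxylic acid without an activating agent.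
- Compound 16 is used as its commercial sulfate. The purine is drawn as the 7H tautomer; no step depends on which tautomer is written.

## Route

Step 1
Reactants: 1 N-phthaloyl-L-alanine; 2 L-tyrosine tert-butyl ester
Product: 3 N-phthaloyl-L-alanyl-L-tyrosine tert-butyl ester
Conditions: EDC·HCl, HOBt, CH2Cl2/DMF, 0 °C to rt
Reagents that add atoms: none
Why: Carbodiimide/HOBt amide coupling; the phthalimide nitrogen has no N–H, so the activated alanine cannot form an oxazolone and should keep its configuration, and the amine is acylated far faster than the phenol.

Step 2
Reactants: 3 N-phthaloyl-L-alanyl-L-tyrosine tert-butyl ester; 4 2-(benzyloxy)phenylboronic acid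
Product: 5 N-phthaloyl-L-alanyl-O-[2-(benzyloxy)phenyl]-L-tyrosine tert-butyl ester
Conditions: Cu(OAc)2 (2 equiv), pyridine (5 equiv), 4 Å MS, CH2Cl2, dry air, rt
Reagents that add atoms: none
Why: Chan–Lam O-arylation: the aryl group passes from boron to a divalent copper phenoxide and C–O reductive elimination follows at room temperature. The neutral conditions leave both α-centres, the phthalimide and the tert-butyl ester alone, and the secondary amide N–H is a much poorer partner than the phenol.

Step 3
Reactants: 5 N-phthaloyl-L-alanyl-O-[2-(benzyloxy)phenyl]-L-tyrosine tert-butyl ester
Product: 6 N-phthaloyl-L-alanyl-O-[2-(benzyloxy)-5-iodophenyl]-L-tyrosine tert-butyl ester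
Conditions: NIS (1.05 equiv), TFA (0.2 equiv), MeCN, 0 °C to rt, dark
Reagents that add atoms: N-iodosuccinimide, O=C1CCC(=O)N1I
Why: Electrophilic aromatic iodination with acid-activated NIS. Ring A is a catechol diether and more electron-rich than ring B, and the alkoxy group is a stronger para director than the aryloxy group, so iodine should enter para to the benzyloxy oxygen.

Step 4
Reactants: 6 N-phthaloyl-L-alanyl-O-[2-(benzyloxy)-5-iodophenyl]-L-tyrosine tert-butyl ester
Product: 7 N-phthaloyl-L-alanyl-O-[2-(benzyloxy)-5-iodophenyl]-L-tyrosine
Conditions: HCl (4 M in 1,4-dioxane), rt
Reagents that add atoms: none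
Why: Acidolysis of a tert-butyl ester by alkyl–oxygen cleavage; chloride takes up the tert-butyl cation before it can alkylate an arene. No hydroxide is present, so the phthalimide stays closed and the aryl benzyl ether and aryl iodide are untouched.

Step 5
Reactants: 7 N-phthaloyl-L-alanyl-O-[2-(benzyloxy)-5-iodophenyl]-L-tyrosine
Product: 8 14-membered cyclophane dipeptide acid (phthalimido at the ring A side α-carbon, free CO2H at the ring B side α-carbon, both centres L)
Conditions: Pd(OAc)2 (15 mol%), AgOAc (2.5 equiv), HFIP (5 mM), 90 °C, sealed tube
Reagents that add atoms: none
Why: Backbone-directed palladium-catalysed β-C(sp3)–H arylation, run intramolecularly. Divalent palladium binds the deprotonated amide nitrogen and the carboxylate of 7 as a five-membered N,O-chelate, and acetate-assisted concerted metalation–deprotonation of an alanine methyl C–H bond then gives a five-membered palladacycle fused to that chelate. The tethered aryl iodide adds oxidatively to give a tetravalent palladium aryl alkyl species, C(sp3)–C(sp2) reductive elimination forms the aryl–CH2 bond, and AgOAc removes iodide as AgI and returns palladium as its carboxylate. The closest known reaction type is the amide- and carboxylate-directed methyl arylation of N-phthaloyl alanyl peptides with aryl iodides, including its use to staple peptides into cyclophanes. The one ring closed is the 14-membered meta,para-cyclophane; it closes by reductive elimination from a 15-membered pallada-macrocycle, a ring contraction by one atom that lies outside the Baldwin classes. No stereocentre is formed, and the two existing ones should persist because the alanine nitrogen is a phthalimide without N–H and the tyrosine α-C–H sits inside the chelate ring where the metal cannot reach it. Site selectivity against the tyrosine CH2, the benzylic OCH2 and all aryl C–H bonds comes from the fact that only the N-terminal methyl can form a five-membered palladacycle from the N,O-chelate; ring closure over oligomerisation is favoured by high dilution, and the benzyl and diaryl ethers are safe because no zerovalent palladium is formed.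

Step 6
Reactants: 8 14-membered cyclophane dipeptide acid
Product: 9 methyl ester of the cyclophane dipeptide
Conditions: MeI, KHCO3, DMF, rt
Reagents that add atoms: iodomethane, CI
Why: SN2 O-alkylation of the carboxylate; hydrogencarbonate is too weak a base to deprotonate either α-carbon, the amide or to open the phthalimide. The ester is the electrophile that the amine of the next step needs.

Step 7
Reactants: 9 methyl ester of the cyclophane dipeptide
Product: 11 bridged diketopiperazine benzyl ether (3S,6S), via amino ester 10 (not isolated)
Conditions: N2H4·H2O (2 equiv), MeOH/CH2Cl2, rt; then AcOH (cat.), toluene/2-butanol, 100 °C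
Reagents that add atoms: none
Why: Ing–Manske hydrazinolysis of the phthalimide, then intramolecular aminolysis of the methyl ester (diketopiperazine formation). Amine and ester sit on the two α-carbons flanking the macrocyclic amide, which the strained ring should hold in or near its cis form, and weak-acid catalysis avoids enolisation of either centre.

Step 8
Reactants: 11 bridged diketopiperazine benzyl ether
Product: 12 bridged (2S,5S)-piperazine benzyl ether
Conditions: BH3·THF, THF, reflux; then HCl, MeOH, reflux; aq. NaOH
Reagents that add atoms: none
Why: Borane reduction of both secondary lactams to amines; the electrophilic hydride source leaves aryl and benzyl ethers alone and the stereocentres are not involved. Acidic methanolysis breaks the amine–borane adducts.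

Step 9
Reactants: 12 bridged (2S,5S)-piperazine benzyl ether
Product: 13 N,N'-di-Boc piperazine benzyl ether
Conditions: Boc2O, Et3N, CH2Cl2, rt
Reagents that add atoms: di-tert-butyl dicarbonate, CC(C)(C)OC(=O)OC(=O)OC(C)(C)C
Why: Carbamate formation on both secondary amines; this keeps them from forming aminals or iminium ions with formaldehyde and the aldehyde in steps 11 and 12. The phenol is still benzylated, so no carbonate can form.

Step 10
Reactants: 13 N,N'-di-Boc piperazine benzyl ether
Product: 14 N,N'-di-Boc piperazine phenol
Conditions: H2 (1 atm), 10% Pd/C, EtOAc/MeOH, rt
Reagents that add atoms: none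
Why: Hydrogenolysis of the benzyl aryl ether; the diaryl ether and the carbamates are inert under these conditions.

Step 11
Reactants: 14 N,N'-di-Boc piperazine phenol
Product: 15 N,N'-di-Boc macrocyclic salicylaldehyde
Conditions: MgCl2, Et3N, (CH2O)n, MeCN, reflux
Reagents that add atoms: formaldehyde (as paraformaldehyde), C=O
Why: Magnesium-mediated ortho-formylation of a phenol (Casnati–Skattebøl): the magnesium phenoxide delivers formaldehyde to the ortho carbon and a second formaldehyde oxidises the resulting benzylic alkoxide by hydride transfer. Only one ortho position is free and the para position is blocked, so the regiochemistry is fixed.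

Step 12
Reactants: 15 N,N'-di-Boc macrocyclic salicylaldehyde; 16 2,5,6-triaminopyrimidin-4(3H)-one sulfate
Product: 19 N,N'-di-Boc guanipiperazine A, via Schiff base 17 (not isolated), via 7,8-dihydroguanine aminal 18 (not isolated)
Conditions: NaOAc, DMSO, 80 °C; then air, 100 °C
Reagents that add atoms: none
Why: Traube-type purine synthesis in its oxidative aldehyde variant: the 5-amino group, the most nucleophilic of the three, forms the Schiff base, the neighbouring 6-amino group adds to the imine carbon, and air dehydrogenates the aminal to the aromatic imidazole. The carbamates keep the piperazine nitrogens out of the condensation.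

Step 13
Reactants: 19 N,N'-di-Boc guanipiperazine A
Product: 20 guanipiperazine A
Conditions: TFA/CH2Cl2 (1:1), H2O (2%), rt; then aq. NH3
Reagents that add atoms: none
Why: Acidolysis of both tert-butyl carbamates with loss of 2-methylpropene and CO2; guanine, phenol and diaryl ether are stable to acid, and neutralisation gives the free base without touching the stereocentres.

## Compound list

1 | N-phthaloyl-L-alanine, (S)-2-(1,3-dioxoisoindolin-2-yl)propanoic acid | C[C@H](N1C(=O)c2ccccc2C1=O)C(=O)O | starting material
2 | L-tyrosine tert-butyl ester | CC(C)(C)OC(=O)[C@@H](N)Cc1ccc(O)cc1 | starting material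
3 | N-phthaloyl-L-alanyl-L-tyrosine tert-butyl ester | C[C@H](N1C(=O)c2ccccc2C1=O)C(=O)N[C@@H](Cc1ccc(O)cc1)C(=O)OC(C)(C)C | intermediate
4 | 2-(benzyloxy)phenylboronic acid | OB(O)c1ccccc1OCc1ccccc1 | starting material
5 | N-phthaloyl-L-alanyl-O-[2-(benzyloxy)phenyl]-L-tyrosine tert-butyl ester | C[C@H](N1C(=O)c2ccccc2C1=O)C(=O)N[C@@H](Cc1ccc(Oc2ccccc2OCc2ccccc2)cc1)C(=O)OC(C)(C)C | intermediate
6 | N-phthaloyl-L-alanyl-O-[2-(benzyloxy)-5-iodophenyl]-L-tyrosine tert-butyl ester | C[C@H](N1C(=O)c2ccccc2C1=O)C(=O)N[C@@H](Cc1ccc(Oc2cc(I)ccc2OCc2ccccc2)cc1)C(=O)OC(C)(C)C | intermediate
7 | N-phthaloyl-L-alanyl-O-[2-(benzyloxy)-5-iodophenyl]-L-tyrosine (precursor of the key step) | C[C@H](N1C(=O)c2ccccc2C1=O)C(=O)N[C@@H](Cc1ccc(Oc2cc(I)ccc2OCc2ccccc2)cc1)C(=O)O | intermediate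
8 | 14-membered cyclophane dipeptide acid; L-configured α-carbons, phthalimido on the ring A side, CO2H on the ring B side, benzyloxy on ring A (product of the key step) | OC(=O)[C@@H]1Cc2ccc(cc2)Oc2cc(ccc2OCc2ccccc2)C[C@H](N2C(=O)c3ccccc3C2=O)C(=O)N1 | intermediate
9 | methyl ester of 8 | COC(=O)[C@@H]1Cc2ccc(cc2)Oc2cc(ccc2OCc2ccccc2)C[C@H](N2C(=O)c3ccccc3C2=O)C(=O)N1 | intermediate
10 | amino ester: 9 with the phthalimide replaced by NH2 | COC(=O)[C@@H]1Cc2ccc(cc2)Oc2cc(ccc2OCc2ccccc2)C[C@H](N)C(=O)N1 | intermediate (not isolated)
11 | bridged (3S,6S)-diketopiperazine, ring A benzyl ether | c1cc2cc(c1OCc3ccccc3)Oc3ccc(cc3)C[C@H]3C(=O)N[C@H](C(=O)N3)C2 | intermediate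
12 | bridged (2S,5S)-piperazine, ring A benzyl ether | c1cc2cc(c1OCc3ccccc3)Oc3ccc(cc3)C[C@H]3CN[C@H](CN3)C2 | intermediate
13 | N,N'-di-Boc derivative of 12 | c1cc2cc(c1OCc3ccccc3)Oc3ccc(cc3)C[C@H]3CN(C(=O)OC(C)(C)C)[C@H](CN3C(=O)OC(C)(C)C)C2 | intermediate
14 | N,N'-di-Boc bridged piperazine with free ring A phenol | c1cc2cc(c1O)Oc1ccc(cc1)C[C@H]1CN(C(=O)OC(C)(C)C)[C@H](CN1C(=O)OC(C)(C)C)C2 | intermediate
15 | N,N'-di-Boc macrocyclic salicylaldehyde (CHO ortho to OH, meta to the CH2 arm) | O=Cc1cc2cc(c1O)Oc1ccc(cc1)C[C@H]1CN(C(=O)OC(C)(C)C)[C@H](CN1C(=O)OC(C)(C)C)C2 | intermediate
16 | 2,5,6-triaminopyrimidin-4(3H)-one sulfate | Nc1nc(N)c(N)c(=O)[nH]1.OS(=O)(=O)O | starting material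
17 | Schiff base of 15 with the 5-amino group of 16 | Nc1nc(N)c(N=Cc2cc3cc(c2O)Oc2ccc(cc2)C[C@H]2CN(C(=O)OC(C)(C)C)[C@H](CN2C(=O)OC(C)(C)C)C3)c(=O)[nH]1 | intermediate (not isolated)
18 | 8-aryl-7,8-dihydroguanine aminal (either configuration at C8, lost on oxidation) | Nc1nc2NC(c3cc4cc(c3O)Oc3ccc(cc3)C[C@H]3CN(C(=O)OC(C)(C)C)[C@H](CN3C(=O)OC(C)(C)C)C4)Nc2c(=O)[nH]1 | intermediate (not isolated)
19 | N,N'-di-Boc guanipiperazine A | Nc1nc2nc(-c3cc4cc(c3O)Oc3ccc(cc3)C[C@H]3CN(C(=O)OC(C)(C)C)[C@H](CN3C(=O)OC(C)(C)C)C4)[nH]c2c(=O)[nH]1 | intermediate
20 | guanipiperazine A | Nc1nc2nc(-c3cc4cc(c3O)Oc3ccc(cc3)C[C@H]3CN[C@H](CN3)C4)[nH]c2c(=O)[nH]1 | target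

## Step count and least certain steps

Total: 13 steps. Longest linear sequence: 13 steps (from 1 or 2); 4 and 16 enter in steps 2 and 12.

**Step 5 (key step).**
- Risk: the tethered aryl iodide may fail to reach the palladacycle. While the amide nitrogen is still bound, aryl and alkyl must sit cis on the metal, which folds ring B into a tighter loop than the final ring. The consequences would be coupling between two molecules, loss of iodine by protonolysis, or stalling.
- Fallback: close the same 14-membered ring at the ether oxygen after making the aryl–CH2 bond intermolecularly. It sets out from 3 and returns at 8.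
  - Acidolysis of 3 with HCl in dioxane should give N-phthaloyl-L-alanyl-L-tyrosine F1.
  - O-Benzylation of 2-bromo-4-iodophenol (BnBr, K2CO3, acetone) should give 1-(benzyloxy)-2-bromo-4-iodobenzene F2.
  - The same backbone-directed methyl arylation, now between two molecules (Pd(OAc)2, AgOAc, HFIP, 80 °C), should join F1 and F2 at the iodide only and give the 3-bromo-4-benzyloxyphenylalanyl-tyrosine F3.
  - An intramolecular Ullmann etherification of F3 (CuI, N,N-dimethylglycine, Cs2CO3, dioxane, 90 °C, high dilution) should then close the diaryl ether to 8.

**Step 12.**
- Risk: incomplete dehydrogenation of the aminal, oxidative breakdown of the electron-rich triaminopyrimidinone or of the phenol under air at 100 °C, and poor solubility of 16.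
- Fallback: the acylation/cyclodehydration form of the Traube synthesis, with no oxidant in the ring-forming step. It sets out from 15 and returns at 19.
  - Pinnick oxidation of 15 (NaClO2, NaH2PO4, 2-methyl-2-butene, tBuOH/H2O) should give the salicylic acid F4.
  - Coupling with the 5-amino group of 16 (EDC·HCl, HOBt, Et3N, DMF) should give the 5-amide F5.
  - Heating F5 in aq. NaOH/EtOH should close the imidazole by loss of water to 19; the carbamates are stable to base.

**Step 3.**
- Risk: iodination at the wrong carbon (para to the aryloxy oxygen, or ortho to oxygen on ring B) or double iodination, with regioisomers that are hard to separate.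
- Fallback: bring the iodine in on a ring whose pattern is fixed by the reagent. It sets out from 3, bypasses step 2 as well, and returns at 6.
  - SNAr of the phenoxide of 3 on 2-fluoro-4-iodobenzaldehyde (K2CO3, DMF, 60 °C) should give the 2-aryloxy-4-iodobenzaldehyde F6.
  - Baeyer–Villiger (Dakin-type) oxidation with mCPBA in CH2Cl2 should give the aryl formate F7.
  - Methanolysis (KHCO3, MeOH, 0 °C) should give the phenol F8.
  - Benzylation (BnBr, K2CO3, acetone) should give 6.

**Step 7.**
- Risk: hydrazine may attack the methyl ester in competition with the phthalimide, or the transannular lactamisation may be slow if the macrocyclic amide is held trans, with epimerisation on long heating.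
- Fallback: activate the acid instead of using an ester. It sets out from 8, skips step 6, and returns at 11.
  - Hydrazinolysis of 8 (N2H4·H2O, EtOH, 60 °C), where no ester is present, should give the amino acid F9.
  - Lactamisation at high dilution (EDC·HCl, HOAt, DMF, 0 °C to rt) should give 11.

## Further compounds

F1 | step 5 | N-phthaloyl-L-alanyl-L-tyrosine | C[C@H](N1C(=O)c2ccccc2C1=O)C(=O)N[C@@H](Cc1ccc(O)cc1)C(=O)O
F2 | step 5 | 1-(benzyloxy)-2-bromo-4-iodobenzene | Brc1cc(I)ccc1OCc1ccccc1
F3 | step 5 | N-phthaloyl-3-bromo-4-(benzyloxy)-L-phenylalanyl-L-tyrosine | O=C(N[C@@H](Cc1ccc(O)cc1)C(=O)O)[C@H](Cc1ccc(OCc2ccccc2)c(Br)c1)N1C(=O)c2ccccc2C1=O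
F4 | step 12 | N,N'-di-Boc macrocyclic salicylic acid | OC(=O)c1cc2cc(c1O)Oc1ccc(cc1)C[C@H]1CN(C(=O)OC(C)(C)C)[C@H](CN1C(=O)OC(C)(C)C)C2
F5 | step 12 | 5-aroylamino-2,6-diaminopyrimidin-4(3H)-one from F4 | Nc1nc(N)c(NC(=O)c2cc3cc(c2O)Oc2ccc(cc2)C[C@H]2CN(C(=O)OC(C)(C)C)[C@H](CN2C(=O)OC(C)(C)C)C3)c(=O)[nH]1
F6 | step 3 | N-phthaloyl-L-alanyl-O-(2-formyl-5-iodophenyl)-L-tyrosine tert-butyl ester | C[C@H](N1C(=O)c2ccccc2C1=O)C(=O)N[C@@H](Cc1ccc(Oc2cc(I)ccc2C=O)cc1)C(=O)OC(C)(C)C
F7 | step 3 | N-phthaloyl-L-alanyl-O-[2-(formyloxy)-5-iodophenyl]-L-tyrosine tert-butyl ester | C[C@H](N1C(=O)c2ccccc2C1=O)C(=O)N[C@@H](Cc1ccc(Oc2cc(I)ccc2OC=O)cc1)C(=O)OC(C)(C)C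
F8 | step 3 | N-phthaloyl-L-alanyl-O-(2-hydroxy-5-iodophenyl)-L-tyrosine tert-butyl ester | C[C@H](N1C(=O)c2ccccc2C1=O)C(=O)N[C@@H](Cc1ccc(Oc2cc(I)ccc2O)cc1)C(=O)OC(C)(C)C
F9 | step 7 | cyclophane amino acid (8 with NH2 in place of the phthalimide) | OC(=O)[C@@H]1Cc2ccc(cc2)Oc2cc(ccc2OCc2ccccc2)C[C@H](N)C(=O)N1
A1 | alternative 1 | N,N'-di-Boc guanipiperazine A (the same compound as 19) | Nc1nc2nc(-c3cc4cc(c3O)Oc3ccc(cc3)C[C@H]3CN(C(=O)OC(C)(C)C)[C@H](CN3C(=O)OC(C)(C)C)C4)[nH]c2c(=O)[nH]1
A2 | alternative 1 | N,N'-di-Boc macrocyclic salicylaldehyde (the same compound as 15) | O=Cc1cc2cc(c1O)Oc1ccc(cc1)C[C@H]1CN(C(=O)OC(C)(C)C)[C@H](CN1C(=O)OC(C)(C)C)C2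
A3 | alternative 2 | bis-(E)-allylic trichloroacetimidate of the achiral diaryl ether | N=C(OC/C=C/Cc1ccc(OCc2ccccc2)c(Oc2ccc(C/C=C/COC(=N)C(Cl)(Cl)Cl)cc2)c1)C(Cl)(Cl)Cl
A4 | alternative 2 | (S,S)-bis(allylic trichloroacetamide) | C=C[C@H](Cc1ccc(OCc2ccccc2)c(Oc2ccc(C[C@@H](C=C)NC(=O)C(Cl)(Cl)Cl)cc2)c1)NC(=O)C(Cl)(Cl)Cl
A5 | alternative 3 | N-benzyl-N'-Boc cyclo(Gly-L-Tyr) whose tyrosine oxygen carries a 5-(chloromethyl)-2-(tert-butyldimethylsilyloxy)phenyl ring | ClCc1ccc(O[Si](C)(C)C(C)(C)C)c(Oc2ccc(C[C@H]3C(=O)N(Cc4ccccc4)CC(=O)N3C(=O)OC(C)(C)C)cc2)c1
A6 | alternative 3 | para-quinone methide derived from A5 | C=C1C=CC(=O)C(Oc2ccc(C[C@H]3C(=O)N(Cc4ccccc4)CC(=O)N3C(=O)OC(C)(C)C)cc2)=C1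
A7 | alternative 3 | macrocyclic diketopiperazine with free ring A phenol | c1cc2cc(c1O)Oc1ccc(cc1)C[C@H]1C(=O)N(Cc3ccccc3)[C@H](C(=O)N1C(=O)OC(C)(C)C)C2
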